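A complex with two exchanged cannot be built from incoming ligand that the protic impurity has already taken. Both earlier runs hold the ligand at 1.2 equiv, so a curve drawn through them shows nothing about a change of charge, whereas a count of ligand does.

| flask | starting complex | incoming ligand | protic impurity | remark | time |
|---|---|---|---|---|---|
| grey | 0.020 M | 1.2 equiv | 4 mM | run made earlier |  |
| ochre | 0.020 M | 1.2 equiv | 3 mM | run made earlier |  |
| summer | 0.020 M | 1.20 equiv | 6.00 mM |  | 2.0 h |
| midnight | 0.020 M | 2.00 equiv | 6.00 mM |  | 2.0 h |
| autumn | 0.020 M | 4.00 equiv | 6.00 mM |  | 2.0 h |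

| run | time / min | complex with two exchanged / % | complex with one exchanged / % | starting complex / % |
|---|---|---|---|---|
| grey | 3.00 | 9.2 | 11.3 | 80.5 |
| grey | 5.00 | 14.5 | 13.1 | 72.9 |
| grey | 8.00 | 18.7 | 14.0 | 65.6 |
| grey | 12.0 | 21.9 | 14.6 | 61.5 |
| grey | 20.0 | 24.0 | 16.1 | 56.4 |
| grey | 30.0 | 26.2 | 15.0 | 52.0 |
| grey | 40.0 | 28.0 | 14.9 | 49.9 |
| ochre | 6.00 | 16.7 | 13.2 | 70.3 |
| ochre | 12.0 | 22.1 | 15.0 | 60.6 |
| ochre | 20.0 | 26.2 | 15.4 | 55.3 |
| ochre | 25.0 | 26.3 | 15.3 | 51.8 |
| ochre | 30.0 | 27.1 | 15.8 | 50.4 |
| ochre | 40.0 | 28.9 | 16.0 | 47.3 |

(each reading ± 0.5 percentage points)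

- no earlier run changes the charge of incoming ligand; that part of a forecast is a guess

1. complex with two exchanged at the end, in percent of the starting complex charged, for each flask in turn (summer, midnight, autumn)

I count the usable charge: incoming ligand per starting complex charged, less one for each protic impurity. For summer that is 0.900 equiv, for midnight 1.70 equiv, for autumn 3.70 equiv.

On the top rung of my ladder I put the impurity, and this is an assumption resting on a thin reading. At 40.0 min the two complexes hold 0.709 equiv of ligand in grey and 0.738 equiv in ochre, a gap in the direction of the 0.0500 equiv that separates their impurity charges, though each reading carries 0.5 percentage points.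

Next comes the first exchange: grey loses 19 points of its starting complex in 3.00 min, far faster than the 2.1 points lost between 30.0 min and 40.0 min. Then, in grey, the intermediate levels off: complex with one exchanged reads 14.0 % at 8.00 min and 14.9 % at 40.0 min, while complex with two exchanged climbs from 18.7 % to 28.0 %. Last on my ladder stands a drift: the three grey readings sum to 101 % at 3.00 min and 92.8 % at 40.0 min.

Full exchange takes two ligands. So incoming ligand is the limiting reagent in summer and midnight, with ceilings of 45.0 % and 85.0 %, while autumn, at 3.70 equiv, is bounded by the complex at 100%. I commit to those ceilings and to no closer figure. The forecast says 30 %, 46 % and 71 %, and adds: “The ligand dependence is a guess”.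

The flasks give 31.2 %, 61.4 % and 83.9 %, so midnight stands 15 points above the forecast and below my ceiling for that flask.

    protic impurity + incoming ligand → quenched reagent (k = 14.0 L mol⁻¹ min⁻¹)
    leaving ligand → by-product carried off (k = 0.0510 min⁻¹)
    leaving ligand + complex with one exchanged → side product (k = 2.30 L mol⁻¹ min⁻¹)
    complex with one exchanged + incoming ligand ⇌ leaving ligand + complex with two exchanged (K = 1.60, k = 23.0 L mol⁻¹ min⁻¹)
    starting complex + incoming ligand ⇌ leaving ligand + complex with one exchanged (K = 0.370, k = 4.10 L mol⁻¹ min⁻¹)

Side product carries one incoming ligand. In summer, the two complexes, side product and unreacted incoming ligand together hold 0.901 equiv, against a usable charge of 0.900 equiv. In midnight, 1.33 equiv in the complexes, side product at 16.6 % of the starting complex charged and 0.205 equiv of unreacted incoming ligand add up to 1.70 equiv, against 1.70 equiv.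

The readings stem from a simulated flask from invented constants, and the scatter is random.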